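The runs are simulated with constants of no real substance; the scatter is artificial.

At 2.5 min, the time of reading for Saturday's, Monday's and Tuesday's flasks, the chains have grown past the last earlier reading at 80.0 s, so the earlier curves have to be carried forward by a rule.

all flasks: free monomer 0.99 M; initiator 37 mM

| flask | impurity | remark | time |
|---|---|---|---|
| teal | 1.5 mM | run made earlier |  |
| red | 3.8 mM | run made earlier |  |
| green | 9 mM | run made earlier |  |
| Saturday's | 2.0 mM |  | 2.5 min |
| Monday's | 4.0 mM |  | 2.5 min |
| Tuesday's | 8.0 mM |  | 2.5 min |

- teal (time / s: monomer in chains / %, free monomer / %): 10.0: 3.9, 96.8; 12.0: 4.4, 94.9; 20.0: 7.7, 91.0; 40.0: 14.7, 85.4; 80.0: 25.1, 75.9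
- red (time / s: monomer in chains / %, free monomer / %): 15.0: 5.9, 95.1; 30.0: 11.4, 89.1; 50.0: 17.0, 82.8; 60.0: 19.4, 80.0; 80.0: 23.6, 75.2
- green (time / s: monomer in chains / %, free monomer / %): 15.0: 3.7, 95.0; 30.0: 10.2, 89.5; 50.0: 15.4, 84.9; 60.0: 18.2, 83.0; 80.0: 22.7, 77.2

(each reading ± 0.5 percentage points)

* amount of monomer in chains at the end, in percent of the free monomer charged for Saturday's, Monday's, Tuesday's, in this order
* how the row runs (hardly changes / rises, then falls / falls, then rises / falls all the way / rises all the way)

- "hardly changes" means that all values lie within two and a half points (for a concentration: within two and a half percent of the largest)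

What does the impurity do? Its charge stays below that of initiator even on Tuesday's flask, and the green run lags at its first reading, 3.7% against 5.9% for the red run at the same time. The reckoning here therefore takes each impurity to remove one initiator at the start, with impurity as the limiting reagent of that loss. The balance leaves 35.0 mM on Saturday's flask, 33.0 mM on Monday's and 29.0 mM on Tuesday's: this is the working initiator, the initiator charged less the impurity charged.

How strongly does the rate follow it? Between the green and teal runs the working initiator stands at a ratio of 0.789, but the first-order measure, minus the logarithm of the fraction not yet in chains, read at 80.0 s, stands at 0.891. Within the scatter, that reading matches the square root of the working ratio, 0.888.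

Where does the curve level off? In the teal run the second interval of 40.0 s adds 0.707 of what the first added, which means a time constant of 116 s and a stand near 50.3%. Taking that stand as common to the flasks, and scaling the clock by the square root of working initiator against the teal run's 35.5 mM, gives 36.4%, 35.9% and 34.7%.

The forecast gives 38%, 35.5% and 34%, a row that falls all the way, with its first value above the reckoning here, and adds: "This is an extrapolation, so the uncertainty is a few points."

The flasks give 36.7%, 35.9% and 34.0%, a row that falls all the way; on Tuesday's flask the reckoning stands 0.7 percentage points above the result.

    monomer in chains → over-reaction product (k = 4.90 × 10⁻⁶ s⁻¹)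
    free monomer + initiator → living end + monomer in chains (k = 0.0770 L mol⁻¹ s⁻¹)
    initiator + impurity → spent initiator (k = 520 L mol⁻¹ s⁻¹)
    monomer in chains + living end → free monomer + living end, rate k4*[living end] as long as [monomer in chains] is above zero (k = 0.190 s⁻¹)
    2 living end ⇌ resting dimer (K = 24.0 L mol⁻¹, k = 1.70 L mol⁻¹ s⁻¹)
    free monomer + living end → monomer in chains + living end, rate k6*[living end]*[free monomer] (k = 0.410 L mol⁻¹ s⁻¹)

On Saturday's flask, at the time of reading, living end and resting dimer relax into each other with a half-life of 0.0587 min, both directions taken together, far shorter than that time. At that time living end plus twice resting dimer come to 35.0 mM on Saturday's flask against a working initiator of 35.0 mM, and to 29.0 mM on Tuesday's flask against 29.0 mM.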